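**Retrosynthetic overview**
1. Target ← bis-TBS ether of the macrocycle by global desilylation; the ten-membered ring is the last ring formed.
2. Ten-membered ring ← seco-aldehyde: C3–C4 bond by nickel-catalysed reductive coupling of the C4 alkenyl iodide with the 1-bromoalkyl acetate made from the C3 aldehyde (ring, C3 stereocentre and acetate in one step).
3. Seco-aldehyde ← butenolide allyl bromide (fragment A) + Z-enal (fragment B): C7–C8 bond by indium Barbier allylation (unveils the α-methylene lactone, sets C7 and C8), then angeloylation and TES ether → aldehyde.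
4. Fragment A ← propargyl alcohol, crotonaldehyde, 2-(bromomethyl)acrylic acid: kinetic resolution (C6), trans-hydroalumination/iodination (4Z iodide), ring-closing metathesis (lactone ring, formed first).
5. Fragment B ← propane-1,3-diol, ethyl propiolate: asymmetric alkynylation (C1), syn-carbocupration (9Z).

Assumption: locants C1–C15 follow germacrane numbering of the target (C12 lactone carbonyl, O on C6), and for each chiral ligand the antipode used is taken to be the one that gives the facial sense stated.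

**Fragment A**

Step 1
Reactants: 1 prop-2-yn-1-ol
Product: 2 tert-butyldimethyl(prop-2-yn-1-yloxy)silane
Conditions: TBSCl, imidazole, CH2Cl2, 0 °C → rt
Reagents that add atoms: tert-butyldimethylsilyl chloride CC(C)(C)[Si](C)(C)Cl
Why: Standard silylation of a primary alcohol; the C15 oxygen stays masked until the last step.

Step 2
Reactants: 2 tert-butyldimethyl(prop-2-yn-1-yloxy)silane; 3 (E)-but-2-enal
Product: 5 rac-(E)-7-[(tert-butyldimethylsilyl)oxy]hept-2-en-5-yn-4-ol, via lithium acetylide 4 (not isolated)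
Conditions: n-BuLi, THF, −78 °C; then 3, −78 °C; aq. NH4Cl
Reagents that add atoms: none
Why: 1,2-Addition of a lithium acetylide to an enal gives the racemic alkynyl propenyl carbinol (C6 of the target).

Step 3
Reactants: 5 rac-(E)-7-[(tert-butyldimethylsilyl)oxy]hept-2-en-5-yn-4-ol
Product: 6 (2E,4R)-7-[(tert-butyldimethylsilyl)oxy]hept-2-en-5-yn-4-ol
Conditions: Ti(OiPr)4 (0.2 equiv), D-(−)-diisopropyl tartrate (0.25 equiv), t-BuOOH (0.6 equiv), 4 Å MS, CH2Cl2, −20 °C, to about 55% conversion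
Reagents that add atoms: none
Why: Sharpless kinetic resolution; with the D-(−)-tartrate the (4S)-carbinol is epoxidised fast at its propenyl group, leaving the (4R)-alcohol in high ee.

Step 4
Reactants: 6 (2E,4R)-7-[(tert-butyldimethylsilyl)oxy]hept-2-en-5-yn-4-ol
Product: 8 (2E,4R,5Z)-7-[(tert-butyldimethylsilyl)oxy]-6-iodohepta-2,5-dien-4-ol, via cyclic alkenylaluminate 7 (not isolated)
Conditions: NaAlH2(OCH2CH2OMe)2, THF, −20 → 0 °C; then I2, THF, −78 °C; Rochelle salt
Reagents that add atoms: iodine II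
Why: Hydroxyl-directed trans-hydroalumination puts hydride on C5 and aluminium on C4 in a five-membered alkoxyaluminate; iodinolysis with retention gives the Z-iodide with iodine cis to the carbinol carbon, which fixes the 4Z geometry.

Step 5
Reactants: 9 2-(bromomethyl)prop-2-enoic acid
Product: 10 2-(bromomethyl)prop-2-enoyl chloride
Conditions: (COCl)2, DMF (cat.), CH2Cl2, 0 °C → rt; concentrate
Reagents that add atoms: oxalyl chloride O=C(Cl)C(Cl)=O
Why: Vilsmeier-catalysed acid chloride formation; avoids carbodiimide/DMAP activation, which would attack the allylic bromide.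

Step 6
Reactants: 8 (2E,4R,5Z)-7-[(tert-butyldimethylsilyl)oxy]-6-iodohepta-2,5-dien-4-ol; 10 2-(bromomethyl)prop-2-enoyl chloride
Product: 11 (2E,4R,5Z)-7-[(tert-butyldimethylsilyl)oxy]-6-iodohepta-2,5-dien-4-yl 2-(bromomethyl)prop-2-enoate
Conditions: 2,6-lutidine, CH2Cl2, −20 → 0 °C
Reagents that add atoms: none
Why: O-Acylation with a hindered, non-nucleophilic base; the stereocentre is not touched.

Step 7
Reactants: 11 (2E,4R,5Z)-7-[(tert-butyldimethylsilyl)oxy]-6-iodohepta-2,5-dien-4-yl 2-(bromomethyl)prop-2-enoate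
Product: 12 (5R)-3-(bromomethyl)-5-[(1Z)-3-[(tert-butyldimethylsilyl)oxy]-2-iodoprop-1-en-1-yl]furan-2(5H)-one
Conditions: second-generation Grubbs catalyst (5 mol%), 1,4-benzoquinone (10 mol%), toluene, 70 °C
Reagents that add atoms: none
Why: Ring-closing metathesis: the carbene loads on the propenyl group and closes onto the acrylate to give the butenolide with loss of propene; the trisubstituted iodoalkene is inert and benzoquinone suppresses isomerisation at C6.

**Fragment B**

Step 8
Reactants: 13 propane-1,3-diol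
Product: 14 3-[(triethylsilyl)oxy]propan-1-ol
Conditions: TESCl (1 equiv), imidazole, 13 (4 equiv), CH2Cl2/DMF, 0 °C
Reagents that add atoms: triethylsilyl chloride CC[Si](Cl)(CC)CC
Why: Statistical monosilylation with excess diol; TES is chosen because it can later be turned directly into the aldehyde.

Step 9
Reactants: 14 3-[(triethylsilyl)oxy]propan-1-ol
Product: 15 3-[(triethylsilyl)oxy]propanal
Conditions: Dess–Martin periodinane, NaHCO3, CH2Cl2, 0 °C → rt
Reagents that add atoms: none
Why: Buffered Dess–Martin oxidation of a primary alcohol that leaves the TES ether intact.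

Step 10
Reactants: 15 3-[(triethylsilyl)oxy]propanal; 16 ethyl prop-2-ynoate
Product: 18 ethyl (4S)-4-hydroxy-6-[(triethylsilyl)oxy]hex-2-ynoate, via alkynylzinc 17 (not isolated)
Conditions: 16, Me2Zn, (R,R)-ProPhenol (10 mol%), Ph3PO (20 mol%), toluene, 0 °C; then 15, 4 °C
Reagents that add atoms: none
Why: Zinc–ProPhenol catalysed asymmetric alkynylation; delivery of the alkynylzinc to the Re face of the aldehyde sets C1 as (S).

Step 11
Reactants: 18 ethyl (4S)-4-hydroxy-6-[(triethylsilyl)oxy]hex-2-ynoate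
Product: 19 ethyl (4S)-4-[(tert-butyldimethylsilyl)oxy]-6-[(triethylsilyl)oxy]hex-2-ynoate
Conditions: TBSCl, imidazole, DMF, rt
Reagents that add atoms: tert-butyldimethylsilyl chloride CC(C)(C)[Si](C)(C)Cl
Why: Silylation of the C1 hydroxyl; it also prevents lactonisation in the next step.

Step 12
Reactants: 19 ethyl (4S)-4-[(tert-butyldimethylsilyl)oxy]-6-[(triethylsilyl)oxy]hex-2-ynoate
Product: 20 ethyl (2Z,4S)-4-[(tert-butyldimethylsilyl)oxy]-3-methyl-6-[(triethylsilyl)oxy]hex-2-enoate
Conditions: Me2CuLi (from MeLi and CuI), THF, −78 °C; MeOH then aq. NH4Cl at −78 °C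
Reagents that add atoms: methyllithium [Li]C (methyl delivered as Me2CuLi, [Li+].C[Cu-]C)
Why: Syn-carbocupration (conjugate addition) of the ynoate and cold protonation with retention place the ester carbon cis to C1, which is the 9Z geometry.

Step 13
Reactants: 20 ethyl (2Z,4S)-4-[(tert-butyldimethylsilyl)oxy]-3-methyl-6-[(triethylsilyl)oxy]hex-2-enoate
Product: 21 (2Z,4S)-4-[(tert-butyldimethylsilyl)oxy]-3-methyl-6-[(triethylsilyl)oxy]hex-2-en-1-ol
Conditions: iBu2AlH (2.2 equiv), CH2Cl2, −78 °C; Rochelle salt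
Reagents that add atoms: none
Why: 1,2-Reduction of the enoate to the allylic alcohol without touching the olefin geometry or the silyl ethers.

Step 14
Reactants: 21 (2Z,4S)-4-[(tert-butyldimethylsilyl)oxy]-3-methyl-6-[(triethylsilyl)oxy]hex-2-en-1-ol
Product: 22 (2Z,4S)-4-[(tert-butyldimethylsilyl)oxy]-3-methyl-6-[(triethylsilyl)oxy]hex-2-enal
Conditions: Dess–Martin periodinane, NaHCO3, CH2Cl2, 0 °C; used at once
Reagents that add atoms: none
Why: Buffered, non-acidic oxidation keeps the Z-enal from isomerising.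

**Union and endgame**

Step 15
Reactants: 12 (5R)-3-(bromomethyl)-5-[(1Z)-3-[(tert-butyldimethylsilyl)oxy]-2-iodoprop-1-en-1-yl]furan-2(5H)-one; 22 (2Z,4S)-4-[(tert-butyldimethylsilyl)oxy]-3-methyl-6-[(triethylsilyl)oxy]hex-2-enal
Product: 23 (4S,5R)-4-[(1R,2Z,4S)-4-[(tert-butyldimethylsilyl)oxy]-1-hydroxy-3-methyl-6-[(triethylsilyl)oxy]hex-2-en-1-yl]-5-[(1Z)-3-[(tert-butyldimethylsilyl)oxy]-2-iodoprop-1-en-1-yl]-3-methylideneoxolan-2-one
Conditions: In powder, DMF (dry), 0 °C → rt; neutral work-up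
Reagents that add atoms: none
Why: Indium Barbier allylation through the butenolide γ-carbon: the aldehyde approaches anti to the C6 alkenyl group (trans lactone, C7 S), and a chair Zimmerman–Traxler transition state with the ring-locked E-type allylindium gives the anti C7/C8 relationship (C8 R); the alkenyl iodide is inert to indium.

Step 16
Reactants: 23 the Barbier adduct named in step 15; 24 (Z)-2-methylbut-2-enoic acid (angelic acid)
Product: 26 C8 (Z)-2-methylbut-2-enoate (angelate) of 23, via mixed anhydride 25 (not isolated)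
Conditions: 24, 2,4,6-Cl3C6H2COCl, Et3N, toluene, rt, filter; then 23, toluene, 80 °C
Reagents that add atoms: none
Why: Yamaguchi-type mixed-anhydride acylation without DMAP is stereoconservative for angelates, and the base-free acylation stage avoids 12,6 → 12,8 translactonisation.

Step 17
Reactants: 26 C8 angelate of 23
Product: 27 (1R,2Z,4S)-4-[(tert-butyldimethylsilyl)oxy]-1-{(2R,3S)-2-[(1Z)-3-[(tert-butyldimethylsilyl)oxy]-2-iodoprop-1-en-1-yl]-4-methylidene-5-oxooxolan-3-yl}-3-methyl-6-oxohex-2-en-1-yl (2Z)-2-methylbut-2-enoate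
Conditions: (COCl)2, DMSO, CH2Cl2, −78 → −40 °C; Et3N, −78 → 0 °C
Reagents that add atoms: none
Why: Swern conditions cleave a primary TES ether oxidatively and give the aldehyde directly, while the primary and secondary TBS ethers survive.

Step 18
Reactants: 27 the C3 aldehyde named in step 17
Product: 29 (1S,3S,6S,7S,8R)-3-acetoxy-1,15-bis[(tert-butyldimethylsilyl)oxy]-8-[(Z)-2-methylbut-2-enoyloxy]germacra-4Z,9Z,11(13)-trien-12,6-olide, via bromoalkyl acetate 28 (not isolated)
Conditions: AcBr (1.05 equiv), ZnBr2 (2 mol%), CH2Cl2, −30 °C, evaporate; then NiBr2·glyme (20 mol%), cyclopropane-bridged bis(indanyl-oxazoline) ligand (24 mol%), Mn powder, NaI, DMA/THF, 0 °C, syringe-pump addition to 2 mM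
Reagents that add atoms: acetyl bromide CC(=O)Br
Why: Proposed new method: the aldehyde adds AcBr to give a 1-bromoalkyl acetate (both C3 epimers), zerovalent nickel inserts into the C4–I bond with retention of the Z geometry, the alkenylnickel (reduced by Mn to the monovalent state) abstracts the tethered bromine, the α-acetoxyalkyl radical recombines within the same molecule to a trivalent alkenyl(alkyl)nickel species, and reductive elimination forms the C3–C4 bond and the ten-membered ring; because C3 passes through a planar radical the two bromide epimers converge, and the chiral bis(oxazoline) together with the 1,3-anti preference relative to the C1 silyl ether selects (3S) with the acetate already in place; the closest known reaction types are nickel-catalysed enantioconvergent couplings of 1-haloalkyl esters made in situ from aldehydes and acyl halides, and nickel-catalysed asymmetric reductive alkenyl halide–alkyl halide cross-electrophile couplings, neither shown as a medium-ring macrocyclisation.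

Step 19
Reactants: 29 the bis-TBS macrocycle named in step 18
Product: 30 (1S,3S,6S,7S,8R)-3-acetoxy-1,15-dihydroxy-8-[(Z)-2-methylbut-2-enoyloxy]germacra-4Z,9Z,11(13)-trien-12,6-olide (CNP0153210.4)
Conditions: HF·pyridine, pyridine, THF, 0 °C → rt
Reagents that add atoms: none
Why: Buffered fluoride desilylation removes both TBS ethers under mildly acidic conditions that avoid acetate migration, angelate isomerisation and Michael addition to the α-methylene lactone.

**Compound list**
1 | prop-2-yn-1-ol | C#CCO | starting material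
2 | tert-butyldimethyl(prop-2-yn-1-yloxy)silane | C#CCO[Si](C)(C)C(C)(C)C | intermediate
3 | (E)-but-2-enal | C/C=C/C=O | starting material
4 | lithium 3-[(tert-butyldimethylsilyl)oxy]prop-1-yn-1-ide | [Li]C#CCO[Si](C)(C)C(C)(C)C | intermediate
5 | rac-(E)-7-[(tert-butyldimethylsilyl)oxy]hept-2-en-5-yn-4-ol | C/C=C/C(O)C#CCO[Si](C)(C)C(C)(C)C | intermediate
6 | (2E,4R)-7-[(tert-butyldimethylsilyl)oxy]hept-2-en-5-yn-4-ol | C/C=C/[C@@H](O)C#CCO[Si](C)(C)C(C)(C)C | intermediate
7 | sodium cyclic alkoxy(alkenyl)bis(2-methoxyethoxy)aluminate from 6 (Al on C6 of the heptadiene, O–Al–C five-membered ring) | C/C=C/[C@H]1O[Al-](OCCOC)(OCCOC)C(CO[Si](C)(C)C(C)(C)C)=C1.[Na+] | intermediate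
8 | (2E,4R,5Z)-7-[(tert-butyldimethylsilyl)oxy]-6-iodohepta-2,5-dien-4-ol | C/C=C/[C@@H](O)/C=C(\I)CO[Si](C)(C)C(C)(C)C | intermediate
9 | 2-(bromomethyl)prop-2-enoic acid | C=C(CBr)C(=O)O | starting material
10 | 2-(bromomethyl)prop-2-enoyl chloride | C=C(CBr)C(=O)Cl | intermediate
11 | (2E,4R,5Z)-7-[(tert-butyldimethylsilyl)oxy]-6-iodohepta-2,5-dien-4-yl 2-(bromomethyl)prop-2-enoate | C/C=C/[C@@H](OC(=O)C(=C)CBr)/C=C(\I)CO[Si](C)(C)C(C)(C)C | intermediate
12 | (5R)-3-(bromomethyl)-5-[(1Z)-3-[(tert-butyldimethylsilyl)oxy]-2-iodoprop-1-en-1-yl]furan-2(5H)-one | O=C1O[C@@H](/C=C(\I)CO[Si](C)(C)C(C)(C)C)C=C1CBr | intermediate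
13 | propane-1,3-diol | OCCCO | starting material
14 | 3-[(triethylsilyl)oxy]propan-1-ol | OCCCO[Si](CC)(CC)CC | intermediate
15 | 3-[(triethylsilyl)oxy]propanal | O=CCCO[Si](CC)(CC)CC | intermediate
16 | ethyl prop-2-ynoate | C#CC(=O)OCC | starting material
17 | (3-ethoxy-3-oxoprop-1-yn-1-yl)(methyl)zinc | C[Zn]C#CC(=O)OCC | intermediate
18 | ethyl (4S)-4-hydroxy-6-[(triethylsilyl)oxy]hex-2-ynoate | CCOC(=O)C#C[C@@H](O)CCO[Si](CC)(CC)CC | intermediate
19 | ethyl (4S)-4-[(tert-butyldimethylsilyl)oxy]-6-[(triethylsilyl)oxy]hex-2-ynoate | CCOC(=O)C#C[C@@H](O[Si](C)(C)C(C)(C)C)CCO[Si](CC)(CC)CC | intermediate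
20 | ethyl (2Z,4S)-4-[(tert-butyldimethylsilyl)oxy]-3-methyl-6-[(triethylsilyl)oxy]hex-2-enoate | CCOC(=O)/C=C(/C)[C@@H](O[Si](C)(C)C(C)(C)C)CCO[Si](CC)(CC)CC | intermediate
21 | (2Z,4S)-4-[(tert-butyldimethylsilyl)oxy]-3-methyl-6-[(triethylsilyl)oxy]hex-2-en-1-ol | OC/C=C(/C)[C@@H](O[Si](C)(C)C(C)(C)C)CCO[Si](CC)(CC)CC | intermediate
22 | (2Z,4S)-4-[(tert-butyldimethylsilyl)oxy]-3-methyl-6-[(triethylsilyl)oxy]hex-2-enal | O=C/C=C(/C)[C@@H](O[Si](C)(C)C(C)(C)C)CCO[Si](CC)(CC)CC | intermediate
23 | (4S,5R)-4-[(1R,2Z,4S)-4-[(tert-butyldimethylsilyl)oxy]-1-hydroxy-3-methyl-6-[(triethylsilyl)oxy]hex-2-en-1-yl]-5-[(1Z)-3-[(tert-butyldimethylsilyl)oxy]-2-iodoprop-1-en-1-yl]-3-methylideneoxolan-2-one | C=C1C(=O)O[C@@H](/C=C(\I)CO[Si](C)(C)C(C)(C)C)[C@@H]1[C@H](O)/C=C(/C)[C@@H](O[Si](C)(C)C(C)(C)C)CCO[Si](CC)(CC)CC | intermediate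
24 | (Z)-2-methylbut-2-enoic acid (angelic acid) | C/C=C(/C)C(=O)O | starting material
25 | (Z)-2-methylbut-2-enoic 2,4,6-trichlorobenzoic anhydride | C/C=C(/C)C(=O)OC(=O)c1c(Cl)cc(Cl)cc1Cl | intermediate
26 | C8 angelate of 23: (1R,2Z,4S)-4-[(tert-butyldimethylsilyl)oxy]-1-{(2R,3S)-2-[(1Z)-3-[(tert-butyldimethylsilyl)oxy]-2-iodoprop-1-en-1-yl]-4-methylidene-5-oxooxolan-3-yl}-3-methyl-6-[(triethylsilyl)oxy]hex-2-en-1-yl (2Z)-2-methylbut-2-enoate | C=C1C(=O)O[C@@H](/C=C(\I)CO[Si](C)(C)C(C)(C)C)[C@@H]1[C@H](OC(=O)/C(C)=C\C)/C=C(/C)[C@@H](O[Si](C)(C)C(C)(C)C)CCO[Si](CC)(CC)CC | intermediate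
27 | C3 aldehyde: as 26 with the 6-[(triethylsilyl)oxy] terminus replaced by 6-oxo | C=C1C(=O)O[C@@H](/C=C(\I)CO[Si](C)(C)C(C)(C)C)[C@@H]1[C@H](OC(=O)/C(C)=C\C)/C=C(/C)[C@@H](O[Si](C)(C)C(C)(C)C)CC=O | intermediate
28 | 1-bromoalkyl acetate: as 27 with the aldehyde carbon as CH(Br)OAc (both C3 epimers) | C=C1C(=O)O[C@@H](/C=C(\I)CO[Si](C)(C)C(C)(C)C)[C@@H]1[C@H](OC(=O)/C(C)=C\C)/C=C(/C)[C@@H](O[Si](C)(C)C(C)(C)C)CC(Br)OC(C)=O | intermediate
29 | (1S,3S,6S,7S,8R)-3-acetoxy-1,15-bis[(tert-butyldimethylsilyl)oxy]-8-[(Z)-2-methylbut-2-enoyloxy]germacra-4Z,9Z,11(13)-trien-12,6-olide | C=C1C(=O)O[C@H]2/C=C(/CO[Si](C)(C)C(C)(C)C)[C@@H](OC(C)=O)C[C@H](O[Si](C)(C)C(C)(C)C)/C(C)=C\[C@@H](OC(=O)/C(C)=C\C)[C@H]12 | intermediate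
30 | (1S,3S,6S,7S,8R)-3-acetoxy-1,15-dihydroxy-8-[(Z)-2-methylbut-2-enoyloxy]germacra-4Z,9Z,11(13)-trien-12,6-olide (CNP0153210.4) | C=C1C(=O)O[C@H]2/C=C(/CO)[C@@H](OC(C)=O)C[C@H](O)/C(C)=C\[C@@H](OC(=O)/C(C)=C\C)[C@H]12 | target

**Totals and risk**

Total step count: 19. Longest linear sequence: 12 steps (steps 8–19, from propane-1,3-diol).

Three steps most likely to fail:

Step 18 (the proposed nickel macrocyclisation). The α-acetoxyalkyl radical may add to the α-methylene lactone or be captured intermolecularly, and AcBr may attack a silyl ether. The fallback sets out from 27 and comes back at 29. Aldehyde 27 is cyclised under classical Nozaki–Hiyama–Kishi conditions (excess CrCl2, NiCl2 1 mol%, DMSO/THF, high dilution, rt), a closure known for ten-membered germacranolides, to give the macrocyclic (3S)-allylic alcohol F1, which is acetylated (Ac2O, DMAP, pyridine) to 29. If the (3R)-epimeric alcohol F2 forms instead, Mitsunobu esterification with acetic acid (PPh3, DIAD) inverts C3 and gives 29 directly.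

Step 15 (Barbier union). The C8 configuration rests on a chair transition state and could be eroded by the β-branched Z-enal. The fallback sets out from 12 and 22 and comes back at 26. If the (8S)-epimeric adduct F3 is the main product, it is esterified with angelic acid 24 under Mitsunobu conditions (PPh3, DIAD, toluene, 0 °C), which inverts C8 while installing the angelate and so gives 26 without step 16.

Step 16 (angeloylation). The hindered C8 alcohol may react slowly, and the angelate may isomerise to the tiglate or the lactone may migrate to O8. The fallback sets out from 23 and comes back at 26. Alcohol 23 is acylated with 2-[bis(2,2,2-trifluoroethoxy)phosphoryl]propanoic acid (DCC, CH2Cl2) to the phosphonopropanoate ester F4, and a Still–Gennari olefination (KHMDS, 18-crown-6, THF, −78 °C; then acetaldehyde) builds the Z-trisubstituted double bond of the angelate on the ester.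

**Further compounds**
F1 | step 18 | (1S,3S,6S,7S,8R)-1,15-bis[(tert-butyldimethylsilyl)oxy]-3-hydroxy-8-[(Z)-2-methylbut-2-enoyloxy]germacra-4Z,9Z,11(13)-trien-12,6-olide | C=C1C(=O)O[C@H]2/C=C(/CO[Si](C)(C)C(C)(C)C)[C@@H](O)C[C@H](O[Si](C)(C)C(C)(C)C)/C(C)=C\[C@@H](OC(=O)/C(C)=C\C)[C@H]12
F2 | step 18 | (3R)-epimer of F1 | C=C1C(=O)O[C@H]2/C=C(/CO[Si](C)(C)C(C)(C)C)[C@H](O)C[C@H](O[Si](C)(C)C(C)(C)C)/C(C)=C\[C@@H](OC(=O)/C(C)=C\C)[C@H]12
F3 | step 15 | (8S)-epimer of 23 (side-chain carbinol 1S) | C=C1C(=O)O[C@@H](/C=C(\I)CO[Si](C)(C)C(C)(C)C)[C@@H]1[C@@H](O)/C=C(/C)[C@@H](O[Si](C)(C)C(C)(C)C)CCO[Si](CC)(CC)CC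
F4 | step 16 | C8 2-[bis(2,2,2-trifluoroethoxy)phosphoryl]propanoate of 23 (both epimers at the phosphonate carbon) | C=C1C(=O)O[C@@H](/C=C(\I)CO[Si](C)(C)C(C)(C)C)[C@@H]1[C@H](OC(=O)C(C)P(=O)(OCC(F)(F)F)OCC(F)(F)F)/C=C(/C)[C@@H](O[Si](C)(C)C(C)(C)C)CCO[Si](CC)(CC)CC
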